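**Assumption:** nigrasin I has no stereocentre and no stereodefined alkene (it is achiral), so no stereochemistry needs to be set and the compound drawn is a single species.

## Retrosynthetic overview

1. Target 13 ⇐ global MOM removal from 12; the C3–prenyl bond ⇐ C3-lithiation/prenylation of flavone 11.
2. Flavone 11 ⇐ o-hydroxyaryl ynone ⇐ key step: photo-Fries rearrangement of aryl arylpropiolate 10, where recombination of the aryloxyl/acyl radical pair forges C4–C4a.
3. The phenol oxygen is used three times: it carries the prenyl group (Claisen, giving C8), then the acyl group (photo-Fries, giving C4a), then becomes O1. This fixes the 1,1-dimethylallyl group at C8 rather than C6.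
4. Ester 10 ⇐ phenol 6 (from 3,5-bis(MOMO)phenol 3, by O-prenylation and Claisen) + arylpropiolic acid 9 (from iodide 7 + propiolic acid); 3 and 7 both come from resorcinol bis-MOM ether 2.
5. Ring order: rings A and B are both taken intact from resorcinol; only the pyranone C ring is built, in step 8.

## Route

**Step 1**
Reactants: 1, resorcinol
Product: 2, 1,3-bis(methoxymethoxy)benzene
Conditions: MOMCl, i-Pr2NEt, CH2Cl2, 0 °C → rt
Reagents that add atoms: chloromethyl methyl ether, COCCl
Why: Standard Williamson-type acetal protection of both phenols; 2 serves both the A-ring and B-ring branches.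

**Step 2**
Reactants: 2, 1,3-bis(methoxymethoxy)benzene
Product: 3, 3,5-bis(methoxymethoxy)phenol
Conditions: [Ir(OMe)(cod)]2 (cat.), dtbpy, B2pin2, THF, 80 °C; then aq. NaOH, 30% H2O2, 0 °C → rt (one pot)
Reagents that add atoms: hydrogen peroxide, OO
Why: Sterically controlled Ir-catalysed C–H borylation occurs only at C5 (the one C–H with no ortho substituent), and basic peroxide oxidation of the ArBpin gives the phenol without touching the MOM ethers.

**Step 3**
Reactants: 3, 3,5-bis(methoxymethoxy)phenol; 4, prenyl bromide (1-bromo-3-methylbut-2-ene)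
Product: 5, 1,3-bis(methoxymethoxy)-5-[(3-methylbut-2-en-1-yl)oxy]benzene
Conditions: K2CO3, acetone, reflux
Reagents that add atoms: none
Why: Williamson O-alkylation of the only free phenol with the primary allylic bromide (SN2).

**Step 4**
Reactants: 5, aryl prenyl ether
Product: 6, 3,5-bis(methoxymethoxy)-2-(2-methylbut-3-en-2-yl)phenol
Conditions: PhNEt2, 190 °C, Ar
Reagents that add atoms: none
Why: Aromatic ortho-Claisen [3,3] rearrangement with allyl inversion gives the 1,1-dimethylallyl group next to the phenol; the two ortho positions are equivalent, and the amine solvent suppresses acid-mediated cyclisation of the product.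

**Step 5**
Reactants: 2, 1,3-bis(methoxymethoxy)benzene
Product: 7, 1-iodo-2,4-bis(methoxymethoxy)benzene
Conditions: NIS (1.0 equiv), MeCN, 0 °C → rt, dark
Reagents that add atoms: N-iodosuccinimide, O=C1CCC(=O)N1I
Why: Electrophilic aromatic iodination goes to C4 (para to one OMOM, ortho to the other) rather than the hindered C2, under neutral conditions that leave the MOM ethers intact.

**Step 6**
Reactants: 7, 1-iodo-2,4-bis(methoxymethoxy)benzene; 8, propiolic acid
Product: 9, 3-[2,4-bis(methoxymethoxy)phenyl]prop-2-ynoic acid
Conditions: PdCl2(PPh3)2 (cat.), dppb, DBU, DMSO, 25–35 °C; citric acid work-up (pH ≈ 4)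
Reagents that add atoms: none
Why: Copper-free Sonogashira coupling of an aryl iodide with propiolic acid; keeping the temperature low avoids decarboxylative second coupling.

**Step 7**
Reactants: 6, 3,5-bis(methoxymethoxy)-2-(2-methylbut-3-en-2-yl)phenol; 9, arylpropiolic acid
Product: 10, 3,5-bis(methoxymethoxy)-2-(2-methylbut-3-en-2-yl)phenyl 3-[2,4-bis(methoxymethoxy)phenyl]prop-2-ynoate
Conditions: DCC, DMAP (cat.), CH2Cl2, 0 °C → rt
Reagents that add atoms: none
Why: Steglich esterification is neutral (safe for MOM groups and alkenes) and is the usual way to make aryl 3-arylpropiolates, including from hindered phenols.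

**Step 8 (key step)**
Reactants: 10, aryl arylpropiolate
Product: 11, 2-[2,4-bis(methoxymethoxy)phenyl]-5,7-bis(methoxymethoxy)-8-(2-methylbut-3-en-2-yl)-4H-chromen-4-one
Conditions: hν (254 nm, quartz), degassed MeCN (ca. 5 mM), 20 °C; then K2CO3, 60 °C (same pot)
Reagents that add atoms: none
Why: Photo-Fries rearrangement: homolysis of the ArO–C(O) bond gives a caged aryloxyl/alkynoyl radical pair (the alkynoyl radical does not decarbonylate) that recombines at the only free ortho carbon to form C4–C4a, and the resulting o-hydroxyaryl ynone closes by 6-endo-dig oxa-Michael addition under aprotic carbonate conditions. The para-Fries isomer (which cannot cyclise) and recovered 6 are expected by-products and are separable.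

**Step 9**
Reactants: 11, protected 3-H flavone; 4, prenyl bromide
Product: 12, 2-[2,4-bis(methoxymethoxy)phenyl]-5,7-bis(methoxymethoxy)-8-(2-methylbut-3-en-2-yl)-3-(3-methylbut-2-en-1-yl)-4H-chromen-4-one
Conditions: LDA (1.2 equiv), THF, −78 °C, 20 min; CuBr·SMe2; then 4, −78 → 0 °C
Reagents that add atoms: none
Why: Directed C3-lithiation of the flavone (the vinylic C3–H is acidified and chelated by C4=O and the 2'-OMOM) followed by copper-mediated SN2 allylation at the primary carbon of prenyl bromide gives the linear prenyl group; there are no free OH groups and the 1,1-dimethylallyl group has no allylic hydrogens.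

**Step 10**
Reactants: 12, tetra-MOM 3-prenylflavone
Product: 13, nigrasin I, 2-(2,4-dihydroxyphenyl)-5,7-dihydroxy-8-(2-methylbut-3-en-2-yl)-3-(3-methylbut-2-en-1-yl)-4H-chromen-4-one
Conditions: 3 M aq. HCl–MeOH (1:5), 45 °C
Reagents that add atoms: none
Why: Mild acidic acetal hydrolysis removes all four MOM ethers; these conditions are tolerated by prenyl groups and by o-(1,1-dimethylallyl)phenols in related prenylated flavonoids and chalcones.

## Compound list

1 | resorcinol | Oc1cccc(O)c1 | starting material
2 | 1,3-bis(methoxymethoxy)benzene | COCOc1cccc(OCOC)c1 | intermediate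
3 | 3,5-bis(methoxymethoxy)phenol | COCOc1cc(O)cc(OCOC)c1 | intermediate
4 | prenyl bromide (1-bromo-3-methylbut-2-ene) | CC(C)=CCBr | starting material
5 | 1,3-bis(methoxymethoxy)-5-[(3-methylbut-2-en-1-yl)oxy]benzene | COCOc1cc(OCC=C(C)C)cc(OCOC)c1 | intermediate
6 | 3,5-bis(methoxymethoxy)-2-(2-methylbut-3-en-2-yl)phenol | C=CC(C)(C)c1c(O)cc(OCOC)cc1OCOC | intermediate
7 | 1-iodo-2,4-bis(methoxymethoxy)benzene | COCOc1ccc(I)c(OCOC)c1 | intermediate
8 | propiolic acid | C#CC(=O)O | starting material
9 | 3-[2,4-bis(methoxymethoxy)phenyl]prop-2-ynoic acid | COCOc1ccc(C#CC(=O)O)c(OCOC)c1 | intermediate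
10 | 3,5-bis(methoxymethoxy)-2-(2-methylbut-3-en-2-yl)phenyl 3-[2,4-bis(methoxymethoxy)phenyl]prop-2-ynoate | C=CC(C)(C)c1c(OC(=O)C#Cc2ccc(OCOC)cc2OCOC)cc(OCOC)cc1OCOC | intermediate
11 | 2-[2,4-bis(methoxymethoxy)phenyl]-5,7-bis(methoxymethoxy)-8-(2-methylbut-3-en-2-yl)-4H-chromen-4-one | C=CC(C)(C)c1c(OCOC)cc(OCOC)c2c(=O)cc(-c3ccc(OCOC)cc3OCOC)oc12 | intermediate
12 | 2-[2,4-bis(methoxymethoxy)phenyl]-5,7-bis(methoxymethoxy)-8-(2-methylbut-3-en-2-yl)-3-(3-methylbut-2-en-1-yl)-4H-chromen-4-one | C=CC(C)(C)c1c(OCOC)cc(OCOC)c2c(=O)c(CC=C(C)C)c(-c3ccc(OCOC)cc3OCOC)oc12 | intermediate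
13 | nigrasin I | C=CC(C)(C)c1c(O)cc(O)c2c(=O)c(CC=C(C)C)c(-c3ccc(O)cc3O)oc12 | target

## Summary

**Total steps:** 10

**Longest linear sequence:** 8 steps (1 → 2 → 3 → 5 → 6 → 10 → 11 → 12 → 13; steps 1, 2, 3, 4, 7, 8, 9, 10)

**Steps most likely to fail, with fallbacks:**

1. **Step 8 (photo-Fries/cyclisation).** Risks are competing para-migration, cage escape back to phenol 6, secondary photochemistry, and 5-exo (aurone) closure. Fallback: make the same ynone ionically. Ortho-formylate 6 (MgCl2, Et3N, paraformaldehyde), add lithiated 2,4-bis(methoxymethoxy)phenylacetylene (from 7), oxidise with MnO2 and cyclise with K2CO3. This sets C4–C4a by ortho-formylation instead of acyl migration.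
2. **Step 4 (aromatic Claisen).** Risks are para-Claisen/Cope products, loss of isoprene, and dihydrobenzofuran formation at 190 °C. Fallback: ortho-brominate 3 (NBS), protect the phenol, and install the 1,1-dimethylallyl group by Pd-catalysed branched-selective (γ) Suzuki coupling with prenyl-Bpin, then unmask the phenol. This replaces the sigmatropic step with a cross-coupling.
3. **Step 9 (C3 lithiation/prenylation).** Risks are competing aryl lithiation between the OMOM groups, ring-opening of the 3-lithioflavone, and SN2' coupling. Fallback: carry the prenyl group in the alkyne. Couple 7 with 5-methylhex-4-en-1-yne, and annulate that aryl alkyne with the salicylaldehyde made from 6 by Rh(III)-catalysed aldehyde C–H activation, which would give 12 directly.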